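**Retrosynthetic overview**
1. Numbering (germacrane): ring A = α-methylene-γ-lactone (O, C6, C7, C11, C12); ring B = 3(2H)-furanone (O, C3, C2, C1, C10); ring C = ten-membered carbocycle C1–C10; C14 = methyl on C10, C15 = methylene on C4.
2. Ring C is opened last at C4–C5 (Nozaki–Hiyama–Kishi closure of a C4 vinyl bromide onto a C5 aldehyde); ring A is opened at C6–C7 (Barbier allylation of 2,2-dimethoxyacetaldehyde by a C7/C11–C13 allyl bromide, then lactonisation).
3. Ring B is opened at C1–C10. The enabling feature is the α-oxy ketone O–C10(CH3)–C1(=O) of ring B, whose C1 carbonyl stands 1,4 to the C8 oxygen through C9. With C8 as a ketone, C10 is the β-carbon of an enone that already carries the ring B oxygen. C1 and C10 are both acceptor carbons and are joined by polarity reversal of a C1 aldehyde (carbene-catalysed Stetter cyclisation).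
4. The Stetter precursor is an acyclic β-(vinyloxy) aldehyde from oxa-Michael union of a C1–C4/C15 bromoallylic alcohol and a C7–C10/C14 ynone; C3 is a temporary stereocentre that relays to C10 and is erased on dehydrogenation to the furanone.
5. Order of ring formation: B (step 8), A (step 15), C (step 19).

Key step: step 8

Remark (assumption): compounds 1, 2, 7, 8, 18 and 21 are taken as purchased. Either enantiomer of alcohol 6 would serve, since C3 is erased in step 9; the (S) form is chosen as the one expected to reinforce the catalyst in step 8. The sense of induction of each chiral catalyst is assigned by analogy (in step 10, by a test reaction), and the antipodal catalyst is available in every case.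

**Step 1**
Reactants: 1 3-[(tert-butyldimethylsilyl)oxy]propanal; 2 bromoethene
Product: 4 rac-2-bromo-5-[(tert-butyldimethylsilyl)oxy]pent-1-en-3-ol, via 1-bromo-1-lithioethene 3 (not isolated)
Conditions: LiN(iPr)2, THF–Et2O–pentane, −110 °C; then 1, −110 to −90 °C; H2O
Reagents that add atoms: none
Why: At −110 °C deprotonation of bromoethene gives the carbenoid 3, which adds to the aldehyde carbonyl faster than it decomposes (1,2-addition of an α-halovinyllithium), giving the racemic 2-bromoallylic alcohol whose stereocentre is corrected in steps 2 and 3.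

**Step 2**
Reactants: 4 rac-2-bromo-5-[(tert-butyldimethylsilyl)oxy]pent-1-en-3-ol
Product: 5 2-bromo-5-[(tert-butyldimethylsilyl)oxy]pent-1-en-3-one
Conditions: Dess–Martin periodinane, NaHCO3, CH2Cl2, 0 °C to rt
Reagents that add atoms: none
Why: Dess–Martin oxidation converts the allylic alcohol into the α-bromo enone under buffered, non-basic conditions that spare the silyl ether and avoid β-elimination of silyloxide.

**Step 3**
Reactants: 5 2-bromo-5-[(tert-butyldimethylsilyl)oxy]pent-1-en-3-one
Product: 6 (3S)-2-bromo-5-[(tert-butyldimethylsilyl)oxy]pent-1-en-3-ol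
Conditions: (R)-tetrahydro-1-methyl-3,3-diphenyl-1H,3H-pyrrolo[1,2-c][1,3,2]oxazaborole (20 mol %), catecholborane, toluene, −78 °C; H2O
Reagents that add atoms: none
Why: Corey–Bakshi–Shibata reduction, in which the 1-bromovinyl group acts as the large substituent so that the (R)-oxazaborolidine should deliver hydride to give the (S)-carbinol; this sets the temporary C3 stereocentre.

**Step 4**
Reactants: 7 methyl 2,2-dimethoxyacetate; 8 prop-1-yn-1-ylmagnesium bromide
Product: 9 1,1-dimethoxypent-3-yn-2-one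
Conditions: THF, −78 °C; H2O
Reagents that add atoms: none
Why: Acyl substitution of the α,α-dialkoxy ester by the alkynyl Grignard reagent stops at the ketone because the chelated magnesium hemiketalate survives at −78 °C until work-up.

**Step 5**
Reactants: 6 (3S)-2-bromo-5-[(tert-butyldimethylsilyl)oxy]pent-1-en-3-ol; 9 1,1-dimethoxypent-3-yn-2-one
Product: 10 (3E)-4-{[(3S)-2-bromo-5-[(tert-butyldimethylsilyl)oxy]pent-1-en-3-yl]oxy}-1,1-dimethoxypent-3-en-2-one
Conditions: PMe3 (10 mol %), CH2Cl2, 0 °C to rt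
Reagents that add atoms: none
Why: Phosphine-catalysed oxa-Michael addition, in which PMe3 adds to the ynone, the zwitterion deprotonates the alcohol and the alkoxide adds to C10 with loss of PMe3, should give the thermodynamically favoured (E)-β-alkoxy enone with the C3–O bond, and hence the C3 configuration, untouched.

**Step 6**
Reactants: 10 (3E)-4-{[(3S)-2-bromo-5-[(tert-butyldimethylsilyl)oxy]pent-1-en-3-yl]oxy}-1,1-dimethoxypent-3-en-2-one
Product: 11 (3E)-4-{[(3S)-2-bromo-5-hydroxypent-1-en-3-yl]oxy}-1,1-dimethoxypent-3-en-2-one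
Conditions: HF·pyridine, pyridine, THF, 0 °C; used directly
Reagents that add atoms: none
Why: Buffered fluoride cleaves the primary silyl ether (desilylation) without hydrolysing the dimethyl acetal or the vinylogous ester.

**Step 7**
Reactants: 11 (3E)-4-{[(3S)-2-bromo-5-hydroxypent-1-en-3-yl]oxy}-1,1-dimethoxypent-3-en-2-one
Product: 12 (3S)-4-bromo-3-{[(2E)-5,5-dimethoxy-4-oxopent-2-en-2-yl]oxy}pent-4-enal
Conditions: Dess–Martin periodinane, NaHCO3, CH2Cl2, 0 °C; used crude
Reagents that add atoms: none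
Why: Dess–Martin oxidation gives the β-(vinyloxy) aldehyde under buffered conditions, and the product is used crude because it is prone to E1cB loss of the enol ether oxygen on silica or with base.

**Step 8**
Reactants: 12 (3S)-4-bromo-3-{[(2E)-5,5-dimethoxy-4-oxopent-2-en-2-yl]oxy}pent-4-enal
Product: 13 (2S,5S)-5-(1-bromoethenyl)-2-(3,3-dimethoxy-2-oxopropyl)-2-methyloxolan-3-one
Conditions: (5aS,10bR)-5a,10b-dihydro-2-(pentafluorophenyl)-4H,6H-indeno[2,1-b][1,2,4]triazolo[4,3-d][1,4]oxazinium tetrafluoroborate (20 mol %), KN(SiMe3)2 (18 mol %), toluene, 23 °C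
Reagents that add atoms: none
Why: The triazolylidene carbene adds to the C1 aldehyde and proton transfer gives the enaminol (an acyl anion equivalent), which adds to C10, the β-carbon of the (E)-β-alkoxy enone, before protonation of the C9 enolate and release of the carbene (intramolecular Stetter reaction). The closest known reaction type is the asymmetric intramolecular Stetter cyclisation of aldehydes onto β-oxy-β-alkyl acceptors that gives 2,2-disubstituted benzofuran-3-ones with an oxygen-bearing quaternary centre, together with the aliphatic aldehyde variant that forms quaternary centres. Ring B closes in the 5-exo-trig mode, the ring oxygen already linking C3 and C10. The new C10 stereocentre is set by the chiral carbene, which shields one face of the enone (the (5aS,10bR) salt is proposed as the matched enantiomer), and is reinforced by the C3 substituent, which sits pseudo-equatorial in the envelope-like transition state and places the C9 chain cis to it, as in 5-exo acyl radical closures to cis-2,5-disubstituted oxolan-3-ones. The step needs conjugate addition to outrun cross-benzoin attack on the C8 ketone (seven-membered ring) and base-induced β-elimination of the enol ether oxygen; the five-membered transition state, the E geometry of the acceptor and the use of less base than triazolium salt (no free amide) should secure this.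

**Step 9**
Reactants: 13 (2S,5S)-5-(1-bromoethenyl)-2-(3,3-dimethoxy-2-oxopropyl)-2-methyloxolan-3-one
Product: 14 (2S)-5-(1-bromoethenyl)-2-(3,3-dimethoxy-2-oxopropyl)-2-methylfuran-3(2H)-one
Conditions: IBX, 4-methoxypyridine N-oxide, DMSO, 25 °C
Reagents that add atoms: none
Why: IBX-mediated dehydrogenation through the C1 enol can only introduce the C2=C3 double bond, since C10 is quaternary and the C8 ketone has no removable β-hydrogen, so the oxolanone becomes the 3(2H)-furanone and the C3 stereocentre is erased.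

**Step 10**
Reactants: 14 (2S)-5-(1-bromoethenyl)-2-(3,3-dimethoxy-2-oxopropyl)-2-methylfuran-3(2H)-one
Product: 15 (2S)-5-(1-bromoethenyl)-2-[(2R)-2-hydroxy-3,3-dimethoxypropyl]-2-methylfuran-3(2H)-one
Conditions: tetrahydro-1-methyl-3,3-diphenyl-1H,3H-pyrrolo[1,2-c][1,3,2]oxazaborole of the enantiomeric series that gives the (8R)-carbinol, catecholborane, toluene–CH2Cl2, −78 °C; H2O
Reagents that add atoms: none
Why: Corey–Bakshi–Shibata reduction of the α-keto acetal, with the configuration of the oxazaborolidine deciding the face of hydride delivery, should give the (8R)-carbinol, while the vinylogous-ester carbonyl of ring B is inert at −78 °C and the absence of base prevents ring B from opening by a retro-oxa-Michael reaction.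

**Step 11**
Reactants: 15 (2S)-5-(1-bromoethenyl)-2-[(2R)-2-hydroxy-3,3-dimethoxypropyl]-2-methylfuran-3(2H)-one
Product: 16 (2S)-5-(1-bromoethenyl)-2-[(2R)-2-[(tert-butyldimethylsilyl)oxy]-3,3-dimethoxypropyl]-2-methylfuran-3(2H)-one
Conditions: t-BuMe2SiCl, imidazole, DMF, 35 °C
Reagents that add atoms: tert-butyldimethylsilyl chloride, CC(C)(C)[Si](C)(C)Cl
Why: Imidazole-mediated silylation protects O8 as a non-chelating, poorly leaving group for steps 13 to 15.

**Step 12**
Reactants: 16 (2S)-5-(1-bromoethenyl)-2-[(2R)-2-[(tert-butyldimethylsilyl)oxy]-3,3-dimethoxypropyl]-2-methylfuran-3(2H)-one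
Product: 17 (2R)-3-[(2S)-5-(1-bromoethenyl)-2-methyl-3-oxo-2,3-dihydrofuran-2-yl]-2-[(tert-butyldimethylsilyl)oxy]propanal
Conditions: Et3SiOTf, 2,4,6-collidine, CH2Cl2, 0 °C; then H2O
Reagents that add atoms: water, O
Why: The silyl triflate and collidine convert the dimethyl acetal into a collidinium O,N-acetal that water hydrolyses to the aldehyde (non-acidic acetal cleavage), leaving the silyl ether, the furanone and the C8 configuration intact.

**Step 13**
Reactants: 17 (2R)-3-[(2S)-5-(1-bromoethenyl)-2-methyl-3-oxo-2,3-dihydrofuran-2-yl]-2-[(tert-butyldimethylsilyl)oxy]propanal; 18 methyl prop-2-enoate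
Product: 19 methyl (4R)-5-[(2S)-5-(1-bromoethenyl)-2-methyl-3-oxo-2,3-dihydrofuran-2-yl]-4-[(tert-butyldimethylsilyl)oxy]-3-hydroxy-2-methylidenepentanoate (both C3 epimers)
Conditions: 18 (excess), 1,4-diazabicyclo[2.2.2]octane (1 equiv), MeOH, rt, several days
Reagents that add atoms: none
Why: Morita–Baylis–Hillman reaction, in which the ammonium enolate from the amine and methyl acrylate adds to the aldehyde and the amine is then eliminated, gives the α-methylene-β-hydroxy ester whose new carbinol centre is unselective but is destroyed in step 14.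

**Step 14**
Reactants: 19 methyl (4R)-5-[(2S)-5-(1-bromoethenyl)-2-methyl-3-oxo-2,3-dihydrofuran-2-yl]-4-[(tert-butyldimethylsilyl)oxy]-3-hydroxy-2-methylidenepentanoate
Product: 20 methyl (2Z,4R)-5-[(2S)-5-(1-bromoethenyl)-2-methyl-3-oxo-2,3-dihydrofuran-2-yl]-2-(bromomethyl)-4-[(tert-butyldimethylsilyl)oxy]pent-2-enoate
Conditions: PBr3, Et2O, −10 °C
Reagents that add atoms: phosphorus tribromide, BrP(Br)Br
Why: PBr3 activates the allylic alcohol and bromide attacks the methylene terminus (SN2′ allylic transposition), which should give the conjugated, thermodynamically preferred (Z)-2-(bromomethyl)enoate.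

**Step 15**
Reactants: 20 methyl (2Z,4R)-5-[(2S)-5-(1-bromoethenyl)-2-methyl-3-oxo-2,3-dihydrofuran-2-yl]-2-(bromomethyl)-4-[(tert-butyldimethylsilyl)oxy]pent-2-enoate; 21 2,2-dimethoxyacetaldehyde
Product: 23 (4S,5R)-4-{(1R)-2-[(2S)-5-(1-bromoethenyl)-2-methyl-3-oxo-2,3-dihydrofuran-2-yl]-1-[(tert-butyldimethylsilyl)oxy]ethyl}-5-(dimethoxymethyl)-3-methylideneoxolan-2-one, via seco hydroxy ester 22 (not isolated)
Conditions: indium powder (In), THF–H2O (1:1), rt; then pyridinium p-toluenesulfonate (cat.), benzene, 50 °C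
Reagents that add atoms: none
Why: Barbier allylation, in which the (Z)-allylindium species reacts through a chair-like six-membered transition state with the C8-bearing substituent axial (hence the 6,7-syn adduct) and with allylic strain turning C8–H toward the ring so that the aldehyde approaches C7 anti to the C9 chain, should fix C7 and C6 relative to C8, and acid then lactonises the syn γ-hydroxy ester to the cis-fused ring A.

**Step 16**
Reactants: 23 (4S,5R)-4-{(1R)-2-[(2S)-5-(1-bromoethenyl)-2-methyl-3-oxo-2,3-dihydrofuran-2-yl]-1-[(tert-butyldimethylsilyl)oxy]ethyl}-5-(dimethoxymethyl)-3-methylideneoxolan-2-one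
Product: 24 (4R,5R)-4-{(1R)-2-[(2S)-5-(1-bromoethenyl)-2-methyl-3-oxo-2,3-dihydrofuran-2-yl]-1-hydroxyethyl}-5-(dimethoxymethyl)-3-methylideneoxolan-2-one
Conditions: HF·pyridine, pyridine, THF, 0 °C to rt; used at once
Reagents that add atoms: none
Why: Fluoride-mediated desilylation frees O8 while the acetal, the lactone and the vinyl bromide are inert, and the alcohol is acylated at once to forestall translactonisation to O8.

**Step 17**
Reactants: 24 (4R,5R)-4-{(1R)-2-[(2S)-5-(1-bromoethenyl)-2-methyl-3-oxo-2,3-dihydrofuran-2-yl]-1-hydroxyethyl}-5-(dimethoxymethyl)-3-methylideneoxolan-2-one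
Product: 25 (1R)-2-[(2S)-5-(1-bromoethenyl)-2-methyl-3-oxo-2,3-dihydrofuran-2-yl]-1-[(2R,3R)-2-(dimethoxymethyl)-4-methylidene-5-oxooxolan-3-yl]ethyl 2-methylpropanoate
Conditions: isobutyryl chloride, pyridine, 4-(dimethylamino)pyridine (cat.), CH2Cl2, 0 °C
Reagents that add atoms: 2-methylpropanoyl chloride, CC(C)C(=O)Cl
Why: Acyl transfer catalysed by 4-(dimethylamino)pyridine esterifies the only free hydroxyl group with retention at C8.

**Step 18**
Reactants: 25 (1R)-2-[(2S)-5-(1-bromoethenyl)-2-methyl-3-oxo-2,3-dihydrofuran-2-yl]-1-[(2R,3R)-2-(dimethoxymethyl)-4-methylidene-5-oxooxolan-3-yl]ethyl 2-methylpropanoate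
Product: 26 (1R)-2-[(2S)-5-(1-bromoethenyl)-2-methyl-3-oxo-2,3-dihydrofuran-2-yl]-1-[(2R,3R)-2-formyl-4-methylidene-5-oxooxolan-3-yl]ethyl 2-methylpropanoate
Conditions: Et3SiOTf, 2,4,6-collidine, CH2Cl2, 0 °C to rt; then H2O; used crude
Reagents that add atoms: water, O
Why: The same silyl triflate–collidine acetal cleavage as in step 12 unmasks the C5 aldehyde without acid or base, so that the epimerisable C6 centre and both esters survive.

**Step 19**
Reactants: 26 (1R)-2-[(2S)-5-(1-bromoethenyl)-2-methyl-3-oxo-2,3-dihydrofuran-2-yl]-1-[(2R,3R)-2-formyl-4-methylidene-5-oxooxolan-3-yl]ethyl 2-methylpropanoate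
Product: 27 (5S,6R,7R,8R,10S)-5-hydroxy-8-(2-methylpropanoyloxy)-1-oxo-3,10-epoxygermacra-2,4(15),11(13)-trien-12,6-olide (CNP0384113.2)
Conditions: CrCl2 (10 equiv), NiCl2 (2 mol %), degassed DMSO–THF, slow addition of 26 to 0.002 M, rt
Reagents that add atoms: none
Why: Nozaki–Hiyama–Kishi reaction, in which zerovalent nickel inserts into the C4–Br bond, transmetalation gives an alkenyl species of trivalent chromium that adds chemoselectively to the aldehyde under high dilution to close ring C, and addition anti to the C6–O bond (non-chelation control) should give the 5,6-anti, (5S)-configured allylic alcohol.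

**Compound list**
1 | 3-[(tert-butyldimethylsilyl)oxy]propanal | O=CCCO[Si](C)(C)C(C)(C)C | starting material
2 | bromoethene | C=CBr | starting material
3 | 1-bromo-1-lithioethene | [Li]C(Br)=C | intermediate
4 | rac-2-bromo-5-[(tert-butyldimethylsilyl)oxy]pent-1-en-3-ol | C=C(Br)C(O)CCO[Si](C)(C)C(C)(C)C | intermediate
5 | 2-bromo-5-[(tert-butyldimethylsilyl)oxy]pent-1-en-3-one | C=C(Br)C(=O)CCO[Si](C)(C)C(C)(C)C | intermediate
6 | (3S)-2-bromo-5-[(tert-butyldimethylsilyl)oxy]pent-1-en-3-ol | O[C@H](C(Br)=C)CCO[Si](C)(C)C(C)(C)C | intermediate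
7 | methyl 2,2-dimethoxyacetate | COC(OC)C(=O)OC | starting material
8 | prop-1-yn-1-ylmagnesium bromide | CC#C[Mg]Br | starting material
9 | 1,1-dimethoxypent-3-yn-2-one | COC(OC)C(=O)C#CC | intermediate
10 | (3E)-4-{[(3S)-2-bromo-5-[(tert-butyldimethylsilyl)oxy]pent-1-en-3-yl]oxy}-1,1-dimethoxypent-3-en-2-one | COC(OC)C(=O)/C=C(\C)O[C@H](C(Br)=C)CCO[Si](C)(C)C(C)(C)C | intermediate
11 | (3E)-4-{[(3S)-2-bromo-5-hydroxypent-1-en-3-yl]oxy}-1,1-dimethoxypent-3-en-2-one | COC(OC)C(=O)/C=C(\C)O[C@H](C(Br)=C)CCO | intermediate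
12 | (3S)-4-bromo-3-{[(2E)-5,5-dimethoxy-4-oxopent-2-en-2-yl]oxy}pent-4-enal | COC(OC)C(=O)/C=C(\C)O[C@H](C(Br)=C)CC=O | intermediate
13 | (2S,5S)-5-(1-bromoethenyl)-2-(3,3-dimethoxy-2-oxopropyl)-2-methyloxolan-3-one | COC(OC)C(=O)C[C@]1(C)O[C@H](C(Br)=C)CC1=O | intermediate
14 | (2S)-5-(1-bromoethenyl)-2-(3,3-dimethoxy-2-oxopropyl)-2-methylfuran-3(2H)-one | COC(OC)C(=O)C[C@]1(C)OC(=CC1=O)C(Br)=C | intermediate
15 | (2S)-5-(1-bromoethenyl)-2-[(2R)-2-hydroxy-3,3-dimethoxypropyl]-2-methylfuran-3(2H)-one | COC(OC)[C@H](O)C[C@]1(C)OC(=CC1=O)C(Br)=C | intermediate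
16 | (2S)-5-(1-bromoethenyl)-2-[(2R)-2-[(tert-butyldimethylsilyl)oxy]-3,3-dimethoxypropyl]-2-methylfuran-3(2H)-one | COC(OC)[C@H](O[Si](C)(C)C(C)(C)C)C[C@]1(C)OC(=CC1=O)C(Br)=C | intermediate
17 | (2R)-3-[(2S)-5-(1-bromoethenyl)-2-methyl-3-oxo-2,3-dihydrofuran-2-yl]-2-[(tert-butyldimethylsilyl)oxy]propanal | O=C[C@H](O[Si](C)(C)C(C)(C)C)C[C@]1(C)OC(=CC1=O)C(Br)=C | intermediate
18 | methyl prop-2-enoate (methyl acrylate) | C=CC(=O)OC | starting material
19 | methyl (4R)-5-[(2S)-5-(1-bromoethenyl)-2-methyl-3-oxo-2,3-dihydrofuran-2-yl]-4-[(tert-butyldimethylsilyl)oxy]-3-hydroxy-2-methylidenepentanoate (C3 epimers) | C=C(C(=O)OC)C(O)[C@H](O[Si](C)(C)C(C)(C)C)C[C@]1(C)OC(=CC1=O)C(Br)=C | intermediate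
20 | methyl (2Z,4R)-5-[(2S)-5-(1-bromoethenyl)-2-methyl-3-oxo-2,3-dihydrofuran-2-yl]-2-(bromomethyl)-4-[(tert-butyldimethylsilyl)oxy]pent-2-enoate | BrC/C(C(=O)OC)=C\[C@H](O[Si](C)(C)C(C)(C)C)C[C@]1(C)OC(=CC1=O)C(Br)=C | intermediate
21 | 2,2-dimethoxyacetaldehyde | COC(OC)C=O | starting material
22 | methyl (3S,4R)-3-{(1R)-2-[(2S)-5-(1-bromoethenyl)-2-methyl-3-oxo-2,3-dihydrofuran-2-yl]-1-[(tert-butyldimethylsilyl)oxy]ethyl}-4-hydroxy-5,5-dimethoxy-2-methylidenepentanoate | C=C(C(=O)OC)[C@@H]([C@@H](O)C(OC)OC)[C@H](O[Si](C)(C)C(C)(C)C)C[C@]1(C)OC(=CC1=O)C(Br)=C | intermediate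
23 | (4S,5R)-4-{(1R)-2-[(2S)-5-(1-bromoethenyl)-2-methyl-3-oxo-2,3-dihydrofuran-2-yl]-1-[(tert-butyldimethylsilyl)oxy]ethyl}-5-(dimethoxymethyl)-3-methylideneoxolan-2-one | C=C1C(=O)O[C@@H](C(OC)OC)[C@H]1[C@H](O[Si](C)(C)C(C)(C)C)C[C@]1(C)OC(=CC1=O)C(Br)=C | intermediate
24 | (4R,5R)-4-{(1R)-2-[(2S)-5-(1-bromoethenyl)-2-methyl-3-oxo-2,3-dihydrofuran-2-yl]-1-hydroxyethyl}-5-(dimethoxymethyl)-3-methylideneoxolan-2-one | C=C1C(=O)O[C@@H](C(OC)OC)[C@H]1[C@H](O)C[C@]1(C)OC(=CC1=O)C(Br)=C | intermediate
25 | (1R)-2-[(2S)-5-(1-bromoethenyl)-2-methyl-3-oxo-2,3-dihydrofuran-2-yl]-1-[(2R,3R)-2-(dimethoxymethyl)-4-methylidene-5-oxooxolan-3-yl]ethyl 2-methylpropanoate | C=C1C(=O)O[C@@H](C(OC)OC)[C@H]1[C@H](OC(=O)C(C)C)C[C@]1(C)OC(=CC1=O)C(Br)=C | intermediate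
26 | (1R)-2-[(2S)-5-(1-bromoethenyl)-2-methyl-3-oxo-2,3-dihydrofuran-2-yl]-1-[(2R,3R)-2-formyl-4-methylidene-5-oxooxolan-3-yl]ethyl 2-methylpropanoate | C=C1C(=O)O[C@@H](C=O)[C@H]1[C@H](OC(=O)C(C)C)C[C@]1(C)OC(=CC1=O)C(Br)=C | intermediate
27 | (5S,6R,7R,8R,10S)-5-hydroxy-8-(2-methylpropanoyloxy)-1-oxo-3,10-epoxygermacra-2,4(15),11(13)-trien-12,6-olide (CNP0384113.2) | C=C1C(=O)O[C@@H]2[C@H]1[C@H](OC(=O)C(C)C)C[C@]1(C)OC(=CC1=O)C(=C)[C@@H]2O | target

**Step count and risks**
Total step count: 19. Longest linear sequence: 18 steps (steps 1–3 and 5–19; step 4 is the one-step side branch).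

Steps most likely to fail:

1. Step 8 (key step). What may go wrong: base-induced β-elimination of the enol ether oxygen from aldehyde 12 before the carbene engages it, or sluggish addition to the electron-rich vinylogous-ester acceptor. Fallback (radical instead of polar closure of the same bond): the fallback sets out from 12, which is oxidised (NaClO2, NaH2PO4, 2-methyl-2-butene, t-BuOH–H2O) to (3S)-4-bromo-3-{[(2E)-5,5-dimethoxy-4-oxopent-2-en-2-yl]oxy}pent-4-enoic acid F1. This is converted ((PhSe)2, PBu3, CH2Cl2) into Se-phenyl (3S)-4-bromo-3-{[(2E)-5,5-dimethoxy-4-oxopent-2-en-2-yl]oxy}pent-4-eneselenoate F2. Treatment with (Me3Si)3SiH and Et3B/air in benzene at room temperature generates the acyl radical, whose 5-exo-trig addition to the β-alkoxy enone (the established acyl radical route to cis-2,5-disubstituted oxolan-3-ones) should give 13, where the route is rejoined. In this variant C10 is set by the C3 substituent alone.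

2. Step 15. What may go wrong: poor facial selectivity of the allylindium species with respect to the C8 silyloxy centre, giving the wrong C6/C7 pair, or vinylogous elimination of the silyloxy group. Fallback (catalyst control instead of substrate control): the fallback sets out from 19, which is acetylated (Ac2O, 4-(dimethylamino)pyridine, pyridine) to methyl (4R)-3-acetoxy-5-[(2S)-5-(1-bromoethenyl)-2-methyl-3-oxo-2,3-dihydrofuran-2-yl]-4-[(tert-butyldimethylsilyl)oxy]-2-methylidenepentanoate F3. Copper-catalysed SN2′ borylation (bis(pinacolato)diboron, CuCl, LiCl, KOAc, DMF) gives methyl (2E,4R)-5-[(2S)-5-(1-bromoethenyl)-2-methyl-3-oxo-2,3-dihydrofuran-2-yl]-4-[(tert-butyldimethylsilyl)oxy]-2-[(4,4,5,5-tetramethyl-1,3,2-dioxaborolan-2-yl)methyl]pent-2-enoate F4. Allylboration of 21 with F4, catalysed by (R)- or (S)-3,3′-bis(2,4,6-triisopropylphenyl)-1,1′-binaphthyl-2,2′-diyl hydrogen phosphate in toluene at low temperature, passes through the same chair but lets the catalyst choose the aldehyde face and, through the chair, the allyl face. The resulting hydroxy ester 22 is lactonised as in step 15 to 23, where the route is rejoined.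

3. Step 19. What may go wrong: oligomerisation competing with closure of the ten-membered ring, and poor facial selectivity at C5 because transannular strain overrides non-chelation control. Fallback for the selectivity problem (reagent-controlled reduction instead of substrate-controlled addition): the fallback sets out from 26, whose ring closure would then deliver 27 together with its C5 epimer, the (5R)-alcohol F5. The mixture is oxidised (Dess–Martin periodinane, NaHCO3, CH2Cl2) to the ring C dienone, 8-(2-methylpropanoyloxy)-1,5-dioxo-3,10-epoxygermacra-2,4(15),11(13)-trien-12,6-olide F6. The C5 ketone is then reduced with (S)-tetrahydro-1-methyl-3,3-diphenyl-1H,3H-pyrrolo[1,2-c][1,3,2]oxazaborole and catecholborane at −78 °C (or NaBH4–CeCl3 at −78 °C for attack from the ring periphery) to return to 27. This fallback does not cure a failure to cyclise.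

**Further compounds**
F1 | step 8 | (3S)-4-bromo-3-{[(2E)-5,5-dimethoxy-4-oxopent-2-en-2-yl]oxy}pent-4-enoic acid | COC(OC)C(=O)/C=C(\C)O[C@H](C(Br)=C)CC(=O)O
F2 | step 8 | Se-phenyl (3S)-4-bromo-3-{[(2E)-5,5-dimethoxy-4-oxopent-2-en-2-yl]oxy}pent-4-eneselenoate | COC(OC)C(=O)/C=C(\C)O[C@H](C(Br)=C)CC(=O)[Se]c1ccccc1
F3 | step 15 | methyl (4R)-3-acetoxy-5-[(2S)-5-(1-bromoethenyl)-2-methyl-3-oxo-2,3-dihydrofuran-2-yl]-4-[(tert-butyldimethylsilyl)oxy]-2-methylidenepentanoate (C3 epimers) | C=C(C(=O)OC)C(OC(C)=O)[C@H](O[Si](C)(C)C(C)(C)C)C[C@]1(C)OC(=CC1=O)C(Br)=C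
F4 | step 15 | methyl (2E,4R)-5-[(2S)-5-(1-bromoethenyl)-2-methyl-3-oxo-2,3-dihydrofuran-2-yl]-4-[(tert-butyldimethylsilyl)oxy]-2-[(4,4,5,5-tetramethyl-1,3,2-dioxaborolan-2-yl)methyl]pent-2-enoate | COC(=O)/C(CB1OC(C)(C)C(C)(C)O1)=C/[C@H](O[Si](C)(C)C(C)(C)C)C[C@]2(C)OC(=CC2=O)C(Br)=C
F5 | step 19 | (5R,6R,7R,8R,10S)-5-hydroxy-8-(2-methylpropanoyloxy)-1-oxo-3,10-epoxygermacra-2,4(15),11(13)-trien-12,6-olide (C5 epimer of 27) | C=C1C(=O)O[C@@H]2[C@H]1[C@H](OC(=O)C(C)C)C[C@]1(C)OC(=CC1=O)C(=C)[C@H]2O
F6 | step 19 | (6R,7R,8R,10S)-8-(2-methylpropanoyloxy)-1,5-dioxo-3,10-epoxygermacra-2,4(15),11(13)-trien-12,6-olide | C=C1C(=O)O[C@@H]2[C@H]1[C@H](OC(=O)C(C)C)C[C@]1(C)OC(=CC1=O)C(=C)C2=O
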